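**Retrosynthetic overview**
1. Target ⇐ O‑9 acetylation, O‑4 angeloylation, lactone α‑methylenation and reagent‑controlled reduction of a C4 ketone in an (E)‑cyclodecenone epoxy‑lactone.
2. Ten‑membered ring ⇐ ring‑expanding Grob fragmentation of the C4–C10 bond of a trans‑5/7‑fused γ‑iodo tertiary alcohol (C11–I anti‑periplanar to C4–C10 and cis to the C10 methyl, hence the E olefin).
3. That tricycle ⇐ hydroxyl‑directed epoxidation (C7/C8) of a cycloheptenol ⇐ RCM (C7=C8) ⇐ Grignard addition of a C5 homoallyl unit to the C4 ketone.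
4. C9–C10 bond, C10 quaternary centre and the C11–I nucleofuge ⇐ three‑component iodo‑aldol of a cis‑fused 2‑methylcyclopentenone lactone with acrolein (new step).
5. Enone lactone ⇐ Piancatelli rearrangement (3‑methylfurfural + ethyl acetate), lipase resolution, epimerising lactonisation. Ring order: cyclopentenone → γ‑lactone → cycloheptene → oxirane → cyclodecene (by expansion).

Locants: the cyclodeca[b]furan locants of the target (O1, C2 lactone C=O, C3, C3a, C4 … C11, C11a) are used for all intermediates from 6 on; β is the face of the five‑membered carbocycle that carries H‑3a and H‑11a.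
Assumption: the lipase in step 3 acetylates the (1S,5R) antipode of 4 (Kazlauskas rule, large group = the branched ring carbon) and leaves the required (1R,5S) alcohol.

**Step 1**
Reactants: 1 3‑methylfuran‑2‑carbaldehyde; 2 ethyl acetate
Product: 3 ethyl 3‑hydroxy‑3‑(3‑methylfuran‑2‑yl)propanoate (racemic)
Conditions: LDA, THF, −78 °C; then 1; NH4Cl quench
Reagents that add atoms: none
Why: Acetate aldol addition of the lithium enolate to a non‑enolisable heteroaryl aldehyde; the carbinol centre is racemic and is destroyed in step 2.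

**Step 2**
Reactants: 3 ethyl 3‑hydroxy‑3‑(3‑methylfuran‑2‑yl)propanoate
Product: 4 ethyl 2‑[(1R*,5S*)‑5‑hydroxy‑3‑methyl‑2‑oxocyclopent‑3‑en‑1‑yl]acetate (racemic, trans)
Conditions: ZnCl2 (1.5 equiv), 1,4‑dioxane/H2O 1:1, pH ≈ 5.5, 95 °C
Reagents that add atoms: water, O
Why: Piancatelli rearrangement: the furfuryl cation is captured by water at furan C5, the ring opens and conrotatory 4π‑electrocyclisation of the hydroxypentadienyl cation gives the 4‑hydroxy‑5‑substituted cyclopentenone with trans C3a/C11a; the furan 3‑methyl becomes the enone α‑methyl.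

**Step 3**
Reactants: 4 ethyl 2‑[(1R*,5S*)‑5‑hydroxy‑3‑methyl‑2‑oxocyclopent‑3‑en‑1‑yl]acetate (racemate)
Product: 5 ethyl 2‑[(1R,5S)‑5‑hydroxy‑3‑methyl‑2‑oxocyclopent‑3‑en‑1‑yl]acetate
Conditions: Amano lipase PS (Burkholderia cepacia), vinyl acetate, MTBE, 30 °C, stopped at ≈52 % conversion; chromatography
Reagents that add atoms: none
Why: Lipase‑catalysed kinetic resolution by enantioselective acetylation of the (5R) carbinol, which leaves the (1R,5S) alcohol and so fixes the absolute configuration at C11a (S).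

**Step 4**
Reactants: 5 ethyl 2‑[(1R,5S)‑5‑hydroxy‑3‑methyl‑2‑oxocyclopent‑3‑en‑1‑yl]acetate
Product: 6 (3aS,6aS)‑5‑methyl‑3,3a‑dihydro‑2H‑cyclopenta[b]furan‑2,4(6aH)‑dione (cis‑fused enone lactone)
Conditions: CSA (10 mol %), toluene, 90 °C, 4 Å MS
Reagents that add atoms: none
Why: Acid‑catalysed enolisation epimerises C3a (α to the ketone) and only the cis isomer can close the γ‑lactone (transesterification to a cis‑bicyclo[3.3.0] system), so the equilibrium drains into 6 with C11a untouched.

**Step 5**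
Reactants: 6 cis‑fused enone lactone; 7 acrolein
Product: 9 (3aS,9S,10S,11R,11aR) β‑iodo aldol (C10: CH3 β and CH(OH)CH=CH2 α; C11–I β), via aluminium enolate 8 (not isolated)
Conditions: Et2AlI (1.1 equiv), CH2Cl2, −78 °C, 30 min; then 7 (1.5 equiv), −78 °C; pH 7 phosphate buffer
Reagents that add atoms: diethylaluminium iodide, CC[Al](I)CC
Why: Proposed new method: a halo‑aldol three‑component coupling on an α‑methyl cyclic enone, in which Et2AlI binds the ketone and delivers iodide 1,4 to C11 from the convex β face (anti to O‑11a) to give the tetrasubstituted aluminium enolate 8; acrolein then reacts through a closed Zimmerman–Traxler chair on the face anti to the new C–I bond, which sets the C10 quaternary centre (CH3 cis to I) and, with vinyl equatorial and CH3 cis to the enolate oxygen, the 9S carbinol (syn to CH3); the iodide cannot be lost by E1cB because C10 has no hydrogen, so it is kept as the nucleofuge for step 11; the closest known reaction types are the Et2AlI‑ or TiCl4/Bu4NI‑promoted iodo‑aldol of α‑unsubstituted enones and the Me2AlSPh Michael–aldol, neither shown for an α‑quaternary centre or for carrying the halide forward.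

**Step 6**
Reactants: 9 β‑iodo aldol
Product: 10 triethylsilyl ether of 9 (3aS,9S,10S,11R,11aR)
Conditions: TESCl, imidazole, DMF, 0 °C
Reagents that add atoms: chlorotriethylsilane, CC[Si](Cl)(CC)CC
Why: Standard silyl ether protection of the secondary carbinol; it blocks the C9 alkoxide, which under the basic conditions of step 7 would expel iodide in a retro‑iodo‑aldol fragmentation, and changes no stereocentre.

**Step 7**
Reactants: 10 TES‑protected β‑iodo ketone; 11 4‑bromo‑2‑methylbut‑1‑ene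
Product: 13 (3aS,4S,9S,10S,11R,11aR) tertiary alcohol (C4: OH α, CH2CH2C(CH3)=CH2 β), via Grignard reagent 12 (not isolated)
Conditions: 11, Mg, THF, rt; then 10, LaCl3·2LiCl (1.1 equiv), THF, −78 °C; AcOH quench at −78 °C
Reagents that add atoms: none
Why: Lanthanide‑promoted Grignard 1,2‑addition to the ketone (more electrophilic than the lactone, enolisation suppressed) from the convex β face, syn to the C10 methyl and anti to the C9 side chain and lactone, which places C4–OH α; the magnesium alkoxide does not fragment at −78 °C and is protonated cold.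

**Step 8**
Reactants: 13 diene tertiary alcohol
Product: 15 (3aS,4S,9S,10S,11R,11aR) trans‑5/7‑fused cycloheptene diol (C7=C8, C4–OH α, C9–OH α, C11–I β), via cycloheptene TES ether 14 (not isolated)
Conditions: Hoveyda–Grubbs II (5 mol %), CH2Cl2, 40 °C; then MeOH, PPTS, rt
Reagents that add atoms: none
Why: Ring‑closing metathesis of the monosubstituted and the 1,1‑disubstituted olefin gives the trisubstituted cycloheptene, which is necessarily Z in a seven‑membered ring; mild acidic methanolysis then removes the TES group and leaves the tertiary alcohol and iodide intact.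

**Step 9**
Reactants: 15 cycloheptene diol
Product: 16 (3aS,4S,7S,8R,9R,10S,11R,11aR) cis‑epoxy alcohol (7,8‑epoxide α, syn to C9–OH; C9 descriptor changes by CIP priority only)
Conditions: VO(acac)2 (5 mol %), t‑BuOOH, CH2Cl2, 0 °C → rt
Reagents that add atoms: tert‑butyl hydroperoxide, CC(C)(C)OO
Why: Vanadium‑catalysed hydroxyl‑directed epoxidation of a cyclohept‑2‑enol delivers oxygen syn to the allylic C9–OH and sets C7 (S) and C8 (R); it is the only olefin in the molecule.

**Step 10**
Reactants: 16 cis‑epoxy alcohol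
Product: 17 C9 tert‑butyldimethylsilyl ether of 16 (3aS,4S,7S,8R,9R,10S,11R,11aR)
Conditions: TBSOTf (1.1 equiv), 2,6‑lutidine, CH2Cl2, −78 °C
Reagents that add atoms: tert‑butyldimethylsilyl trifluoromethanesulfonate, CC(C)(C)[Si](C)(C)OS(=O)(=O)C(F)(F)F
Why: Silyl ether protection that is selective for the secondary C9–OH over the hindered tertiary C4–OH at low temperature; TBS is chosen because it migrates and cleaves less readily than TES under the alkoxide and enolate conditions that follow.

**Step 11**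
Reactants: 17 trans‑5/7‑fused γ‑iodo tertiary alcohol
Product: 18 (3aS,7S,8R,9R,11aS,10E)‑9‑(tert‑butyldimethylsilyloxy)‑7,8‑epoxy‑7,10‑dimethyl‑3,3a,5,6,7,8,9,11a‑octahydrocyclodeca[b]furan‑2,4‑dione
Conditions: KHMDS (1.05 equiv), THF, −78 → −20 °C; AcOH quench
Reagents that add atoms: none
Why: Ring‑expanding Grob fragmentation (5/7 → 10): the C4 alkoxide pushes, the C4–C10 bond breaks and iodide leaves; the pseudo‑equatorial C11–I bond is anti‑periplanar to C4–C10 and cis to the C10 methyl, so the new C10=C11 bond is E. One equivalent of base is used so that the β‑acyloxy ketone product is not enolised.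

**Step 12**
Reactants: 18 cyclodecenone
Product: 19 (3aR,4R,7S,8R,9R,11aS,10E) C4 alcohol
Conditions: (S)‑Me‑CBS (1.0 equiv), catecholborane, toluene, −78 °C; pH 7 work‑up
Reagents that add atoms: none
Why: Corey–Bakshi–Shibata reduction under reagent control: the branched C3a side is the large group and CH2‑5 the small one, so the (S)‑oxazaborolidine gives the 4R alcohol; lactone, epoxide and olefin are inert to catecholborane at −78 °C.

**Step 13**
Reactants: 19 hydroxy lactone
Product: 22 (3aR,4R,7S,8R,9R,11aS,10E) α‑methylene lactone alcohol, via Mannich base 20 (not isolated), via methiodide 21 (not isolated)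
Conditions: LDA (2.2 equiv), THF, −78 °C (inverse addition); CH2=NMe2+ I−, −78 → 0 °C; then MeI, CH2Cl2/MeOH, rt; aq. NaHCO3
Reagents that add atoms: N,N‑dimethylmethyleneiminium iodide (Eschenmoser's salt), C=[N+](C)C.[I-]
Why: Eschenmoser Mannich methylenation: the alkoxide/lactone‑enolate dianion is aminomethylated at C3, and quaternisation followed by mild E1cB elimination gives the exocyclic methylene; enolate formation also protects the lactone carbonyl from attack by the C4 alkoxide, and no stereocentre is touched.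

**Step 14**
Reactants: 22 α‑methylene lactone alcohol; 23 angelic acid ((Z)‑2‑methylbut‑2‑enoic acid)
Product: 25 (3aR,4R,7S,8R,9R,11aS,10E) C4 angelate, via mixed anhydride 24 (not isolated)
Conditions: 23, 2,4,6‑trichlorobenzoyl chloride, Et3N, toluene, rt; then 22, toluene, 80 °C (no DMAP)
Reagents that add atoms: none
Why: Yamaguchi‑type esterification through the mixed anhydride without a nucleophilic catalyst, the conditions under which the Z (angelate) geometry is kept and not isomerised to tiglate; the carbinol configuration is retained.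

**Step 15**
Reactants: 25 silyl‑protected angelate
Product: 27 target (3aR,4R,7S,8R,9R,11aS,10E)‑9‑acetoxy‑7,8‑epoxy‑7,10‑dimethyl‑3‑methylidene‑2‑oxo‑2,3,3a,4,5,6,7,8,9,11a‑decahydrocyclodeca[b]furan‑4‑yl (2Z)‑2‑methylbut‑2‑enoate, via C9 alcohol 26 (not isolated)
Conditions: TBAF, AcOH, THF, 0 °C → rt; then Ac2O, Et3N, DMAP (cat.), rt
Reagents that add atoms: acetic anhydride, CC(=O)OC(C)=O
Why: Acetic‑acid‑buffered fluoride desilylation (no free alkoxide next to the epoxide, Michael acceptor or esters) followed by standard acylation of the C9 alcohol with retention.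

**Compound list**
1 | 3‑methylfuran‑2‑carbaldehyde | Cc1ccoc1C=O | starting material
2 | ethyl acetate | CCOC(C)=O | starting material
3 | ethyl 3‑hydroxy‑3‑(3‑methylfuran‑2‑yl)propanoate (racemic) | CCOC(=O)CC(O)c1occc1C | intermediate
4 | ethyl 2‑[(1R*,5S*)‑5‑hydroxy‑3‑methyl‑2‑oxocyclopent‑3‑en‑1‑yl]acetate (racemate, trans; SMILES shows one enantiomer) | O=C1C(C)=C[C@H](O)[C@H]1CC(=O)OCC | intermediate
5 | ethyl 2‑[(1R,5S)‑5‑hydroxy‑3‑methyl‑2‑oxocyclopent‑3‑en‑1‑yl]acetate (single enantiomer) | O=C1C(C)=C[C@H](O)[C@H]1CC(=O)OCC | intermediate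
6 | (3aS,6aS)‑5‑methyl‑3,3a‑dihydro‑2H‑cyclopenta[b]furan‑2,4(6aH)‑dione (target locants 3aS,11aS) | O=C1O[C@H]2C=C(C)C(=O)[C@H]2C1 | intermediate
7 | acrolein (prop‑2‑enal) | C=CC=O | starting material
8 | diethylaluminium enolate (C4–OAlEt2, C4=C10(CH3), C11–I β; 3aS,11R,11aR) | O=C1C[C@@H]2C(O[Al](CC)CC)=C(C)[C@@H](I)[C@@H]2O1 | intermediate
9 | (3aS,5S,6R,6aR)‑5‑[(1S)‑1‑hydroxyprop‑2‑en‑1‑yl]‑6‑iodo‑5‑methyltetrahydro‑2H‑cyclopenta[b]furan‑2,4(3H)‑dione (target locants 3aS,9S,10S,11R,11aR) | O=C1C[C@@H]2C(=O)[C@](C)([C@@H](O)C=C)[C@@H](I)[C@@H]2O1 | intermediate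
10 | triethylsilyl ether of 9 (3aS,9S,10S,11R,11aR) | O=C1C[C@@H]2C(=O)[C@](C)([C@@H](O[Si](CC)(CC)CC)C=C)[C@@H](I)[C@@H]2O1 | intermediate
11 | 4‑bromo‑2‑methylbut‑1‑ene | C=C(C)CCBr | starting material
12 | (3‑methylbut‑3‑en‑1‑yl)magnesium bromide | C=C(C)CC[Mg]Br | intermediate
13 | (3aS,4S,9S,10S,11R,11aR) cis‑lactone‑fused cyclopentanol: C4 OH (α) and 3‑methylbut‑3‑enyl (β); C10 CH3 (β) and CH(OTES)CH=CH2 (α); C11–I β | O=C1C[C@@H]2[C@@](O)(CCC(C)=C)[C@](C)([C@@H](O[Si](CC)(CC)CC)C=C)[C@@H](I)[C@@H]2O1 | intermediate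
14 | (3aS,4S,9S,10S,11R,11aR) tricyclic lactone, trans‑5/7‑fused along C4–C10, C7=C8 (7‑CH3), C9–OTES, C4–OH, C11–I | O=C1C[C@@H]2[C@@]3(O)CCC(C)=C[C@H](O[Si](CC)(CC)CC)[C@]3(C)[C@@H](I)[C@@H]2O1 | intermediate
15 | (3aS,4S,9S,10S,11R,11aR) tricyclic diol (as 14 with free C9–OH) | O=C1C[C@@H]2[C@@]3(O)CCC(C)=C[C@H](O)[C@]3(C)[C@@H](I)[C@@H]2O1 | intermediate
16 | (3aS,4S,7S,8R,9R,10S,11R,11aR) tricyclic 7,8‑epoxide (epoxide O, C9–OH and C4–OH all α) | O=C1C[C@@H]2[C@@]3(O)CC[C@]4(C)O[C@@H]4[C@H](O)[C@]3(C)[C@@H](I)[C@@H]2O1 | intermediate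
17 | C9 tert‑butyldimethylsilyl ether of 16 | O=C1C[C@@H]2[C@@]3(O)CC[C@]4(C)O[C@@H]4[C@H](O[Si](C)(C)C(C)(C)C)[C@]3(C)[C@@H](I)[C@@H]2O1 | intermediate
18 | (3aS,7S,8R,9R,11aS,10E)‑9‑(TBS‑oxy)‑7,8‑epoxy‑7,10‑dimethyl‑3,3a,5,6,7,8,9,11a‑octahydrocyclodeca[b]furan‑2,4‑dione | C1C(=O)O[C@H]2/C=C(\C)[C@@H](O[Si](C)(C)C(C)(C)C)[C@H]3O[C@@]3(C)CCC(=O)[C@@H]12 | intermediate
19 | (3aR,4R,7S,8R,9R,11aS,10E) C4 alcohol from 18 | C1C(=O)O[C@H]2/C=C(\C)[C@@H](O[Si](C)(C)C(C)(C)C)[C@H]3O[C@@]3(C)CC[C@@H](O)[C@@H]12 | intermediate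
20 | 3‑(dimethylaminomethyl) lactone (Mannich base of 19; C3 epimers, inconsequential) | CN(C)CC1C(=O)O[C@H]2/C=C(\C)[C@@H](O[Si](C)(C)C(C)(C)C)[C@H]3O[C@@]3(C)CC[C@@H](O)[C@@H]12 | intermediate
21 | trimethylammonium iodide of 20 | C[N+](C)(C)CC1C(=O)O[C@H]2/C=C(\C)[C@@H](O[Si](C)(C)C(C)(C)C)[C@H]3O[C@@]3(C)CC[C@@H](O)[C@@H]12.[I-] | intermediate
22 | (3aR,4R,7S,8R,9R,11aS,10E)‑9‑(TBS‑oxy)‑7,8‑epoxy‑4‑hydroxy‑7,10‑dimethyl‑3‑methylidene‑3a,4,5,6,7,8,9,11a‑octahydrocyclodeca[b]furan‑2(3H)‑one | C=C1C(=O)O[C@H]2/C=C(\C)[C@@H](O[Si](C)(C)C(C)(C)C)[C@H]3O[C@@]3(C)CC[C@@H](O)[C@@H]12 | intermediate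
23 | angelic acid, (Z)‑2‑methylbut‑2‑enoic acid | C/C=C(/C)C(=O)O | starting material
24 | angelic 2,4,6‑trichlorobenzoic anhydride | C/C=C(/C)C(=O)OC(=O)c1c(Cl)cc(Cl)cc1Cl | intermediate
25 | C4 angelate of 22 (3aR,4R,7S,8R,9R,11aS,10E) | C=C1C(=O)O[C@H]2/C=C(\C)[C@@H](O[Si](C)(C)C(C)(C)C)[C@H]3O[C@@]3(C)CC[C@@H](OC(=O)/C(C)=C\C)[C@@H]12 | intermediate
26 | C9 alcohol (desilylated 25) | C=C1C(=O)O[C@H]2/C=C(\C)[C@@H](O)[C@H]3O[C@@]3(C)CC[C@@H](OC(=O)/C(C)=C\C)[C@@H]12 | intermediate
27 | (3aR,4R,7S,8R,9R,11aS,10E)‑9‑acetoxy‑7,8‑epoxy‑7,10‑dimethyl‑3‑methylidene‑2‑oxo‑2,3,3a,4,5,6,7,8,9,11a‑decahydrocyclodeca[b]furan‑4‑yl (2Z)‑2‑methylbut‑2‑enoate | C=C1C(=O)O[C@H]2/C=C(\C)[C@@H](OC(C)=O)[C@H]3O[C@@]3(C)CC[C@@H](OC(=O)/C(C)=C\C)[C@@H]12 | target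

**Totals**
Total step count: 15. Longest linear sequence: 15 steps (1 → 27); the other starting materials enter as single small fragments.

**Three steps most likely to fail**

Step 5 (the proposed new step). The risks are a sluggish aldol of the hindered tetrasubstituted aluminium enolate, iodide addition to acrolein, and the wrong C9 epimer. The fallback uses known chemistry and sets out from 6: conjugate addition of iodotrimethylsilane (CH2Cl2, −78 °C), a known reaction of enones, gives the isolable 4‑(trimethylsilyloxy)‑C4=C10 β‑iodo silyl enol ether F4. A Lewis‑acid Mukaiyama aldol of this tetrasubstituted silyl enol ether with acrolein (TiCl4 or BF3·OEt2, CH2Cl2, −78 °C; open transition state, attack again anti to iodine) then gives the aldol after aqueous work‑up, and the route is rejoined at 9.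

Step 11. The alkoxide may instead enolise the product (β‑elimination of the lactone) or attack the lactone carbonyl. The fallback sets out from 17 and replaces the anionic trigger by a radical one: Suárez alkoxy‑radical fragmentation (PhI(OAc)2, I2, CH2Cl2/cyclohexane, visible light, rt), in which the hypoiodite gives the C4 alkoxy radical, β‑scission of C4–C10 gives the tertiary C10 radical, and this expels the β‑iodine atom. The same enone is formed under non‑basic conditions, and the route is rejoined at 18.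

Step 2. The furfuryl cation of a β‑hydroxy ester may lose a proton to give the furylacrylate instead of rearranging. The fallback sets out from 1: zinc‑mediated Barbier allylation with allyl bromide (Zn, aq. NH4Cl/THF) gives 1‑(3‑methylfuran‑2‑yl)but‑3‑en‑1‑ol F1, whose β‑hydrogens are not activated. Piancatelli rearrangement (ZnCl2, dioxane/H2O, 95 °C) gives racemic trans‑5‑allyl‑4‑hydroxy‑2‑methylcyclopent‑2‑en‑1‑one F2. Chemoselective ozonolysis of the terminal olefin (O3, CH2Cl2, −78 °C; Me2S) gives racemic 2‑[(1R*,5S*)‑5‑hydroxy‑3‑methyl‑2‑oxocyclopent‑3‑en‑1‑yl]acetaldehyde F3, and oxidative esterification (Oxone, EtOH) rejoins the route at 4.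

**Further compounds**
F1 | step 2 | 1‑(3‑methylfuran‑2‑yl)but‑3‑en‑1‑ol (racemic) | Cc1ccoc1C(O)CC=C
F2 | step 2 | trans‑5‑allyl‑4‑hydroxy‑2‑methylcyclopent‑2‑en‑1‑one (racemate; one enantiomer shown) | O=C1C(C)=C[C@H](O)[C@H]1CC=C
F3 | step 2 | 2‑[(1R*,5S*)‑5‑hydroxy‑3‑methyl‑2‑oxocyclopent‑3‑en‑1‑yl]acetaldehyde (racemate; one enantiomer shown) | O=C1C(C)=C[C@H](O)[C@H]1CC=O
F4 | step 5 | (3aS,6R,6aR)‑6‑iodo‑5‑methyl‑4‑(trimethylsilyloxy)‑3,3a,6,6a‑tetrahydro‑2H‑cyclopenta[b]furan‑2‑one | O=C1C[C@@H]2C(O[Si](C)(C)C)=C(C)[C@@H](I)[C@@H]2O1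
F0 | step 11 | none | none
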